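**Retrosynthetic overview**
1. The last skeletal bonds come from an endo- and enantioselective Diels–Alder reaction between a chromene 2′-hydroxychalcone (dienophile) and an acetylated dehydroprenyl chalcone (diene); it closes the cyclohexene and sets its three stereocentres, and methanolysis of six acetates ends the route.
2. The dienophile is made in one ruthenium-carbene operation from a triene ketone and 2,4-diacetoxystyrene: ring-closing metathesis closes the pyran ring by forming its CH=CH bond (C3=C4 of the 2H-chromene) and cross-metathesis forms the chalcone CH=CH bond.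
3. Enabling feature: the only C=C of the pyran ring is a cis CH=CH lying between aromatic carbon C4a and the oxygen-bearing gem-dimethyl carbon C2, the retron of an ortho-vinylaryl 1,1-dimethylallyl ether; the enone CH=CH of the same aroyl unit is a second disubstituted alkene, meta to the first, so one catalyst can make both without cross-talk.
4. The triene ketone comes from 2,4-dihydroxybenzaldehyde (iodination, vinylation, O-propargylation, semi-hydrogenation, vinyl addition, oxidation); the diene comes from 2,4-dihydroxyacetophenone (iodination, Claisen–Schmidt condensation, exchange of methoxymethyl ethers for acetates, Suzuki dienylation).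
5. Ring order: pyran ring (step 8), then cyclohexene (step 17); the benzene rings are bought.

Key step: step 8

Remark on locants: in the cyclohexene, C1 carries the methyl group, C2 is the vinylic CH, C3 carries the ring of the open chalcone, C4 the chromenoyl group, C5 the resorcinol ring and C6 is CH2; the target is (3S,4R,5S), with the C3 aryl cis to the C4 aroyl and the C4 aroyl trans to the C5 aryl.
Assumption: the borate of one VANOL enantiomer is taken to shield the enone face that leads to the (3S,4R,5S) series; that enantiomer is identified in a first screen and step 17 is written for it.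

**Route**

Step 1
Reactants: 1 2,4-dihydroxybenzaldehyde
Product: 2 2,4-dihydroxy-3-iodobenzaldehyde
Conditions: I2 (0.4 equiv), HIO3 (0.2 equiv), EtOH/H2O, 35 °C
Reagents that add atoms: iodine, II; iodic acid, O[I](=O)=O
Why: Oxidative electrophilic aromatic iodination should go to the carbon flanked by both hydroxyl groups, the most nucleophilic position, while iodic acid returns the released iodide to the iodinating species so that only water forms beside the product.

Step 2
Reactants: 2 2,4-dihydroxy-3-iodobenzaldehyde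
Product: 3 3-ethenyl-2,4-dihydroxybenzaldehyde
Conditions: vinylboronic acid pinacol ester (1.5 equiv), Pd(dppf)Cl2 (5 mol%), K2CO3 (3 equiv), dioxane/H2O 4:1, 80 °C
Reagents that add atoms: 2-ethenyl-4,4,5,5-tetramethyl-1,3,2-dioxaborolane, C=CB1OC(C)(C)C(C)(C)O1
Why: Suzuki–Miyaura coupling of an aryl iodide with a vinylboronate tolerates free phenols and the aldehyde, and the wide-bite-angle dppf ligand should cope with the doubly ortho-substituted iodide.

Step 3
Reactants: 3 3-ethenyl-2,4-dihydroxybenzaldehyde
Product: 4 3-ethenyl-2-hydroxy-4-[(2-methylbut-3-yn-2-yl)oxy]benzaldehyde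
Conditions: 3-chloro-3-methylbut-1-yne (1.3 equiv), CuCl2·2H2O (1 mol%), DBU (1.3 equiv), MeCN, 0 °C
Reagents that add atoms: 3-chloro-3-methylbut-1-yne, CC(C)(Cl)C#C
Why: Copper-catalysed propargylic etherification (copper acetylide ionising to a copper-stabilised propargyl cation) gives tertiary aryl propargyl ethers, and only the para hydroxyl reacts because it is the more acidic one and is not hydrogen-bonded to the formyl group.

Step 4
Reactants: 4 3-ethenyl-2-hydroxy-4-[(2-methylbut-3-yn-2-yl)oxy]benzaldehyde
Product: 5 3-ethenyl-2-hydroxy-4-[(2-methylbut-3-en-2-yl)oxy]benzaldehyde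
Conditions: H2 (1 atm), Pd/CaCO3 poisoned with Pb(OAc)2 (Lindlar catalyst), quinoline, EtOAc, rt, stopped after 1 equiv H2
Reagents that add atoms: none
Why: Lindlar semi-hydrogenation should stop at the alkene because the terminal alkyne binds the poisoned palladium surface far more strongly than the aryl vinyl group or the aldehyde; from here on the route stays at or below 40 °C until the ether is cyclised, to avoid Claisen rearrangement of the 1,1-dimethylallyl ether.

Step 5
Reactants: 5 3-ethenyl-2-hydroxy-4-[(2-methylbut-3-en-2-yl)oxy]benzaldehyde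
Product: 6 rac-1-{3-ethenyl-2-hydroxy-4-[(2-methylbut-3-en-2-yl)oxy]phenyl}prop-2-en-1-ol
Conditions: vinylmagnesium bromide (2.3 equiv), THF, −78 to 0 °C; neutral aqueous work-up
Reagents that add atoms: vinylmagnesium bromide, C=C[Mg]Br
Why: Grignard 1,2-addition to the aldehyde after the first equivalent has deprotonated the phenol; the carbinol centre forms as a racemate and is erased in the next step.

Step 6
Reactants: 6 rac-1-{3-ethenyl-2-hydroxy-4-[(2-methylbut-3-en-2-yl)oxy]phenyl}prop-2-en-1-ol
Product: 7 1-{3-ethenyl-2-hydroxy-4-[(2-methylbut-3-en-2-yl)oxy]phenyl}prop-2-en-1-one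
Conditions: MnO2 (15 equiv), CH2Cl2, rt; product kept cold with BHT and used at once
Reagents that add atoms: none
Why: MnO2 oxidises the doubly activated (allylic and benzylic) alcohol under neutral conditions, which should leave the hydrogen-bonded phenol unable to close onto the new vinyl ketone by oxa-Michael addition.

Step 7
Reactants: 1 2,4-dihydroxybenzaldehyde
Product: 9 4-ethenyl-1,3-phenylene diacetate, via dipotassium 4-ethenylbenzene-1,3-diolate 8 (not isolated)
Conditions: Ph3PCH3Br (1.5 equiv), KOtBu (3.5 equiv), THF, 0 °C to rt; then Ac2O (3 equiv), 0 °C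
Reagents that add atoms: methyltriphenylphosphonium bromide, C[P+](c1ccccc1)(c1ccccc1)c1ccccc1.[Br-]; acetic anhydride, CC(=O)OC(C)=O
Why: Wittig methylenation with the non-stabilised ylide works on phenoxide-bearing benzaldehydes, and acetylating the diphenoxide in the same flask avoids isolating the polymerisation-prone vinylresorcinol.

Step 8
Reactants: 7 1-{3-ethenyl-2-hydroxy-4-[(2-methylbut-3-en-2-yl)oxy]phenyl}prop-2-en-1-one; 9 4-ethenyl-1,3-phenylene diacetate
Product: 11 4-[(1E)-3-(5-hydroxy-2,2-dimethyl-2H-chromen-6-yl)-3-oxoprop-1-en-1-yl]-1,3-phenylene diacetate, via 1-(5-hydroxy-2,2-dimethyl-2H-chromen-6-yl)prop-2-en-1-one 10 (not isolated)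
Conditions: RuCl2(SIMes)(=CH-C6H4-2-OiPr) (second-generation Hoveyda–Grubbs catalyst, 5 mol%), 9 (3 equiv), BHT, CH2Cl2 (0.02 M), 40 °C, argon sparge
Reagents that add atoms: none
Why: The ruthenium carbene exchanges onto the ring-bound vinyl group (or the tertiary allyl ether) and [2+2] cycloaddition/cycloreversion through a ruthenacyclobutane joins the two terminal CH groups into the cis CH=CH bond of the pyran ring with loss of ethene, after which the same carbene population couples the electron-poor vinyl ketone of 10 with the electron-rich styrene 9 to the enone, again with loss of ethene. The closest known reaction types are ring-closing metathesis of ortho-vinylphenyl allyl ethers to 2H-chromenes and enone–styrene cross-metathesis, run here as a tandem. The only ring closed is the six-membered pyran ring, closed by ring-closing metathesis between the aryl-bound CH= and the CH= next to the gem-dimethyl carbon, helped by the Thorpe–Ingold effect and with the cis geometry enforced by the ring. No stereocentre is created, and the enone is expected as the E isomer because secondary metathesis equilibrates towards the conjugated trans chalcone. The step needs chemoselectivity between ring closure, cross-coupling and oligomerisation: ring closure is intramolecular, the vinyl ketone does not homodimerise and is meta to the other two alkenes so it cannot cyclise onto them, the chromene alkene once formed is unstrained and shielded by the quaternary carbon, and a stilbene formed by stray cross-metathesis at the ring vinyl group can still ring-close with release of 9. Excess 9, dilution and removal of ethene should drive both events, and the aryl acetates and the chelated phenol are inert to the carbene.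

Step 9
Reactants: 12 1-(2,4-dihydroxyphenyl)ethan-1-one
Product: 13 1-(2,4-dihydroxy-3-iodophenyl)ethan-1-one
Conditions: I2 (0.4 equiv), HIO3 (0.2 equiv), EtOH/H2O, 35 °C
Reagents that add atoms: iodine, II; iodic acid, O[I](=O)=O
Why: The same oxidative electrophilic iodination as in step 1 should again choose the carbon between the two hydroxyl groups.

Step 10
Reactants: 13 1-(2,4-dihydroxy-3-iodophenyl)ethan-1-one
Product: 14 1-[2-hydroxy-3-iodo-4-(methoxymethoxy)phenyl]ethan-1-one
Conditions: MOMCl (1.2 equiv), iPr2NEt (1.5 equiv), CH2Cl2, 0 °C to rt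
Reagents that add atoms: chloromethyl methyl ether, COCCl
Why: O-alkylation with an amine base takes the free para hydroxyl only, since the ortho hydroxyl is locked in a hydrogen bond to the ketone and shielded by iodine.

Step 11
Reactants: 1 2,4-dihydroxybenzaldehyde
Product: 15 2,4-bis(methoxymethoxy)benzaldehyde
Conditions: MOMCl (3 equiv), iPr2NEt (4 equiv), CH2Cl2, 0 °C to reflux
Reagents that add atoms: chloromethyl methyl ether, COCCl
Why: Exhaustive O-alkylation with excess reagent gives the base-stable bis-acetal needed for the aldol condensation.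

Step 12
Reactants: 14 1-[2-hydroxy-3-iodo-4-(methoxymethoxy)phenyl]ethan-1-one; 15 2,4-bis(methoxymethoxy)benzaldehyde
Product: 16 (2E)-3-[2,4-bis(methoxymethoxy)phenyl]-1-[2-hydroxy-3-iodo-4-(methoxymethoxy)phenyl]prop-2-en-1-one
Conditions: KOH (50% aq), EtOH, rt
Reagents that add atoms: none
Why: Claisen–Schmidt condensation of a 2′-hydroxyacetophenone with a non-enolisable aldehyde, with E1cB dehydration giving the E enone.

Step 13
Reactants: 16 (2E)-3-[2,4-bis(methoxymethoxy)phenyl]-1-[2-hydroxy-3-iodo-4-(methoxymethoxy)phenyl]prop-2-en-1-one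
Product: 17 (2E)-1-(2,4-dihydroxy-3-iodophenyl)-3-(2,4-dihydroxyphenyl)prop-2-en-1-one
Conditions: HCl (3 M in MeOH), 45 °C, light excluded
Reagents that add atoms: none
Why: Acid-catalysed acetal exchange with methanol removes the three methoxymethyl groups at a stage where no diene or chromene is present, and the trans enone should resist ring closure to a flavylium ion in the dark.

Step 14
Reactants: 17 (2E)-1-(2,4-dihydroxy-3-iodophenyl)-3-(2,4-dihydroxyphenyl)prop-2-en-1-one
Product: 18 4-[(1E)-3-(2,4-diacetoxy-3-iodophenyl)-3-oxoprop-1-en-1-yl]-1,3-phenylene diacetate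
Conditions: Ac2O (6 equiv), pyridine, DMAP (5 mol%), CH2Cl2, 0 °C to rt
Reagents that add atoms: acetic anhydride, CC(=O)OC(C)=O
Why: Nucleophile-catalysed acylation caps all four phenols, the chelated one included, so that this enone can later not be activated by the borate.

Step 15
Reactants: 19 2-methylbut-1-en-3-yne
Product: 20 4,4,5,5-tetramethyl-2-[(1E)-3-methylbuta-1,3-dien-1-yl]-1,3,2-dioxaborolane
Conditions: pinacolborane (1.05 equiv), Cp2Zr(H)Cl (5 mol%), Et3N (10 mol%), neat, 60 °C
Reagents that add atoms: pinacolborane, CC1(C)OBOC1(C)C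
Why: Zirconocene-hydride-catalysed hydroboration adds B–H syn across the terminal alkyne with boron at the terminal carbon, giving the E dienylboronate and leaving the 1,1-disubstituted alkene untouched.

Step 16
Reactants: 18 4-[(1E)-3-(2,4-diacetoxy-3-iodophenyl)-3-oxoprop-1-en-1-yl]-1,3-phenylene diacetate; 20 4,4,5,5-tetramethyl-2-[(1E)-3-methylbuta-1,3-dien-1-yl]-1,3,2-dioxaborolane
Product: 21 4-[(1E)-3-{2,4-diacetoxy-3-[(1E)-3-methylbuta-1,3-dien-1-yl]phenyl}-3-oxoprop-1-en-1-yl]-1,3-phenylene diacetate
Conditions: Pd(dppf)Cl2 (5 mol%), CsF (3 equiv), anhydrous dioxane, BHT, 70 °C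
Reagents that add atoms: none
Why: Suzuki–Miyaura coupling with anhydrous fluoride activation transfers the dienyl group with retention of the E geometry under conditions that should spare the aryl acetates.

Step 17
Reactants: 11 4-[(1E)-3-(5-hydroxy-2,2-dimethyl-2H-chromen-6-yl)-3-oxoprop-1-en-1-yl]-1,3-phenylene diacetate; 21 4-[(1E)-3-{2,4-diacetoxy-3-[(1E)-3-methylbuta-1,3-dien-1-yl]phenyl}-3-oxoprop-1-en-1-yl]-1,3-phenylene diacetate
Product: 22 [(3S,4R,5S)-3-{2,6-diacetoxy-3-[(2E)-3-(2,4-diacetoxyphenyl)prop-2-enoyl]phenyl}-5-(2,4-diacetoxyphenyl)-1-methylcyclohex-1-en-4-yl](5-hydroxy-2,2-dimethyl-2H-chromen-6-yl)methanone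
Conditions: B(OPh)3 (30 mol%), the appropriate VANOL enantiomer (33 mol%), 4 Å MS, PhCF3, 40 °C; 21 (1.5 equiv)
Reagents that add atoms: none
Why: Diels–Alder reaction of a boron-chelated 2′-hydroxychalcone, in which the chelated phenol and carbonyl of 11 bind the chiral aryl borate so that only this enone is activated (the enone of 21 has no free ortho hydroxyl), the aryl-bearing diene terminus bonds to the α-carbon and the CH2 terminus to the β-carbon, the endo transition state places the C3 aryl cis to the C4 aroyl, the E enone fixes C4/C5 trans, and the ligand shields one face of the chelate so that C3, C4 and C5 should arise as S, R and S; the exo (all-trans) isomer is removed by chromatography.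

Step 18
Reactants: 22 [(3S,4R,5S)-3-{2,6-diacetoxy-3-[(2E)-3-(2,4-diacetoxyphenyl)prop-2-enoyl]phenyl}-5-(2,4-diacetoxyphenyl)-1-methylcyclohex-1-en-4-yl](5-hydroxy-2,2-dimethyl-2H-chromen-6-yl)methanone
Product: 23 [(3S,4R,5S)-3-{3-[(2E)-3-(2,4-dihydroxyphenyl)prop-2-enoyl]-2,6-dihydroxyphenyl}-5-(2,4-dihydroxyphenyl)-1-methylcyclohex-1-en-4-yl](5-hydroxy-2,2-dimethyl-2H-chromen-6-yl)methanone (CNP0115975.1)
Conditions: K2CO3 (0.5 equiv), MeOH/THF, 0 °C to rt; pH 6 buffer work-up
Reagents that add atoms: none
Why: Base-catalysed transesterification of aryl acetates with methanol should be much faster at low temperature than enolisation at C4 or chalcone–flavanone isomerisation, so the six phenols are released without touching the three stereocentres, the enone or the chromene.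

**Compound list**
1 | 2,4-dihydroxybenzaldehyde | O=Cc1ccc(O)cc1O | starting material
2 | 2,4-dihydroxy-3-iodobenzaldehyde | O=Cc1ccc(O)c(I)c1O | intermediate
3 | 3-ethenyl-2,4-dihydroxybenzaldehyde | O=Cc1ccc(O)c(C=C)c1O | intermediate
4 | 3-ethenyl-2-hydroxy-4-[(2-methylbut-3-yn-2-yl)oxy]benzaldehyde | O=Cc1ccc(OC(C)(C)C#C)c(C=C)c1O | intermediate
5 | 3-ethenyl-2-hydroxy-4-[(2-methylbut-3-en-2-yl)oxy]benzaldehyde | O=Cc1ccc(OC(C)(C)C=C)c(C=C)c1O | intermediate
6 | rac-1-{3-ethenyl-2-hydroxy-4-[(2-methylbut-3-en-2-yl)oxy]phenyl}prop-2-en-1-ol | C=CC(O)c1ccc(OC(C)(C)C=C)c(C=C)c1O | intermediate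
7 | 1-{3-ethenyl-2-hydroxy-4-[(2-methylbut-3-en-2-yl)oxy]phenyl}prop-2-en-1-one | C=CC(=O)c1ccc(OC(C)(C)C=C)c(C=C)c1O | intermediate
8 | dipotassium 4-ethenylbenzene-1,3-diolate (not isolated) | C=Cc1ccc([O-])cc1[O-].[K+].[K+] | intermediate
9 | 4-ethenyl-1,3-phenylene diacetate | C=Cc1ccc(OC(C)=O)cc1OC(C)=O | intermediate
10 | 1-(5-hydroxy-2,2-dimethyl-2H-chromen-6-yl)prop-2-en-1-one (not isolated) | C=CC(=O)c1ccc2c(c1O)C=CC(C)(C)O2 | intermediate
11 | 4-[(1E)-3-(5-hydroxy-2,2-dimethyl-2H-chromen-6-yl)-3-oxoprop-1-en-1-yl]-1,3-phenylene diacetate | CC(=O)Oc1ccc(/C=C/C(=O)c2ccc3c(c2O)C=CC(C)(C)O3)c(OC(C)=O)c1 | intermediate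
12 | 1-(2,4-dihydroxyphenyl)ethan-1-one | CC(=O)c1ccc(O)cc1O | starting material
13 | 1-(2,4-dihydroxy-3-iodophenyl)ethan-1-one | CC(=O)c1ccc(O)c(I)c1O | intermediate
14 | 1-[2-hydroxy-3-iodo-4-(methoxymethoxy)phenyl]ethan-1-one | CC(=O)c1ccc(OCOC)c(I)c1O | intermediate
15 | 2,4-bis(methoxymethoxy)benzaldehyde | COCOc1ccc(C=O)c(OCOC)c1 | intermediate
16 | (2E)-3-[2,4-bis(methoxymethoxy)phenyl]-1-[2-hydroxy-3-iodo-4-(methoxymethoxy)phenyl]prop-2-en-1-one | COCOc1ccc(/C=C/C(=O)c2ccc(OCOC)c(I)c2O)c(OCOC)c1 | intermediate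
17 | (2E)-1-(2,4-dihydroxy-3-iodophenyl)-3-(2,4-dihydroxyphenyl)prop-2-en-1-one | Oc1ccc(/C=C/C(=O)c2ccc(O)c(I)c2O)c(O)c1 | intermediate
18 | 4-[(1E)-3-(2,4-diacetoxy-3-iodophenyl)-3-oxoprop-1-en-1-yl]-1,3-phenylene diacetate | CC(=O)Oc1ccc(/C=C/C(=O)c2ccc(OC(C)=O)c(I)c2OC(C)=O)c(OC(C)=O)c1 | intermediate
19 | 2-methylbut-1-en-3-yne | CC(=C)C#C | starting material
20 | 4,4,5,5-tetramethyl-2-[(1E)-3-methylbuta-1,3-dien-1-yl]-1,3,2-dioxaborolane | CC(=C)/C=C/B1OC(C)(C)C(C)(C)O1 | intermediate
21 | 4-[(1E)-3-{2,4-diacetoxy-3-[(1E)-3-methylbuta-1,3-dien-1-yl]phenyl}-3-oxoprop-1-en-1-yl]-1,3-phenylene diacetate | CC(=C)/C=C/c1c(OC(C)=O)ccc(C(=O)/C=C/c2ccc(OC(C)=O)cc2OC(C)=O)c1OC(C)=O | intermediate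
22 | [(3S,4R,5S)-3-{2,6-diacetoxy-3-[(2E)-3-(2,4-diacetoxyphenyl)prop-2-enoyl]phenyl}-5-(2,4-diacetoxyphenyl)-1-methylcyclohex-1-en-4-yl](5-hydroxy-2,2-dimethyl-2H-chromen-6-yl)methanone | CC1=C[C@H](c2c(OC(C)=O)ccc(C(=O)/C=C/c3ccc(OC(C)=O)cc3OC(C)=O)c2OC(C)=O)[C@H](C(=O)c2ccc3c(c2O)C=CC(C)(C)O3)[C@@H](c2ccc(OC(C)=O)cc2OC(C)=O)C1 | intermediate
23 | [(3S,4R,5S)-3-{3-[(2E)-3-(2,4-dihydroxyphenyl)prop-2-enoyl]-2,6-dihydroxyphenyl}-5-(2,4-dihydroxyphenyl)-1-methylcyclohex-1-en-4-yl](5-hydroxy-2,2-dimethyl-2H-chromen-6-yl)methanone | CC1=C[C@H](c2c(O)ccc(C(=O)/C=C/c3ccc(O)cc3O)c2O)[C@H](C(=O)c2ccc3c(c2O)C=CC(C)(C)O3)[C@@H](c2ccc(O)cc2O)C1 | target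

**Step count and risks**

Total step count: 18. Longest linear sequence: 9 steps (steps 1–6, 8, 17, 18).

Steps most likely to fail:

Step 8. The cross-metathesis half may stall through homodimerisation of the styrene or catalyst decay, or the vinyl ketone may be lost to oxa-Michael ring closure or oligomerisation before it is coupled. The fallback separates the two events and forms the enone by aldol chemistry, setting out from 5 and returning at 11. Ring-closing metathesis of 5 with RuCl2(SIMes)(PCy3)(=CHPh) (second-generation Grubbs catalyst, CH2Cl2, 40 °C) closes the same pyran CH=CH bond and should give 5-hydroxy-2,2-dimethyl-2H-chromene-6-carbaldehyde F1. Addition of MeMgBr gives rac-1-(5-hydroxy-2,2-dimethyl-2H-chromen-6-yl)ethan-1-ol F2, and MnO2 oxidation gives 1-(5-hydroxy-2,2-dimethyl-2H-chromen-6-yl)ethan-1-one F3. Claisen–Schmidt condensation of F3 with 15 (KOH, EtOH) gives (2E)-3-[2,4-bis(methoxymethoxy)phenyl]-1-(5-hydroxy-2,2-dimethyl-2H-chromen-6-yl)prop-2-en-1-one F4, and HCl in MeOH gives (2E)-3-(2,4-dihydroxyphenyl)-1-(5-hydroxy-2,2-dimethyl-2H-chromen-6-yl)prop-2-en-1-one F5. Acetylation of the two non-chelated phenols (Ac2O 2.2 equiv, pyridine, 0 °C) then gives 11.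

Step 17. Endo/exo discrimination or enantiofacial control may be poor, and the chelating product may inhibit turnover of the borate. The fallback gives up asymmetric induction in favour of a racemic cycloaddition and resolution, setting out from 11 and 21 and returning at 22. Silver nanoparticles on SiO2 (zerovalent silver, CH2Cl2, 50 °C) should promote the cycloaddition of the 2′-hydroxychalcone with an endo preference, and preparative HPLC on a chiral stationary phase then separates 22 from the (3R,4S,5R)-enantiomer of 22 F6.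

Step 16. Acetates may be lost under the basic fluoride activation, transmetalation at the doubly ortho-substituted iodide may be slow, and the diene may polymerise at 70 °C. The fallback builds the diene in two stages, setting out from 18 and returning at 21. A Mizoroki–Heck reaction of 18 with 2-methylbut-3-en-2-ol (Pd(OAc)2, Bu4NCl, NaHCO3, DMF, 60 °C) gives 4-[(1E)-3-{2,4-diacetoxy-3-[(1E)-3-hydroxy-3-methylbut-1-en-1-yl]phenyl}-3-oxoprop-1-en-1-yl]-1,3-phenylene diacetate F7. Dehydration of the tertiary allylic alcohol (methanesulfonyl chloride, Et3N, CH2Cl2, 0 °C) then gives 21.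

**Further compounds**
F1 | step 8 | 5-hydroxy-2,2-dimethyl-2H-chromene-6-carbaldehyde | O=Cc1ccc2c(c1O)C=CC(C)(C)O2
F2 | step 8 | rac-1-(5-hydroxy-2,2-dimethyl-2H-chromen-6-yl)ethan-1-ol | CC(O)c1ccc2c(c1O)C=CC(C)(C)O2
F3 | step 8 | 1-(5-hydroxy-2,2-dimethyl-2H-chromen-6-yl)ethan-1-one | CC(=O)c1ccc2c(c1O)C=CC(C)(C)O2
F4 | step 8 | (2E)-3-[2,4-bis(methoxymethoxy)phenyl]-1-(5-hydroxy-2,2-dimethyl-2H-chromen-6-yl)prop-2-en-1-one | COCOc1ccc(/C=C/C(=O)c2ccc3c(c2O)C=CC(C)(C)O3)c(OCOC)c1
F5 | step 8 | (2E)-3-(2,4-dihydroxyphenyl)-1-(5-hydroxy-2,2-dimethyl-2H-chromen-6-yl)prop-2-en-1-one | Oc1ccc(/C=C/C(=O)c2ccc3c(c2O)C=CC(C)(C)O3)c(O)c1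
F6 | step 17 | (3R,4S,5R)-enantiomer of 22 | CC1=C[C@@H](c2c(OC(C)=O)ccc(C(=O)/C=C/c3ccc(OC(C)=O)cc3OC(C)=O)c2OC(C)=O)[C@@H](C(=O)c2ccc3c(c2O)C=CC(C)(C)O3)[C@H](c2ccc(OC(C)=O)cc2OC(C)=O)C1
F7 | step 16 | 4-[(1E)-3-{2,4-diacetoxy-3-[(1E)-3-hydroxy-3-methylbut-1-en-1-yl]phenyl}-3-oxoprop-1-en-1-yl]-1,3-phenylene diacetate | CC(C)(O)/C=C/c1c(OC(C)=O)ccc(C(=O)/C=C/c2ccc(OC(C)=O)cc2OC(C)=O)c1OC(C)=O
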